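**Route to emmaosunin (12) by Claisen folding of a methoxylated triketo ester**

## Analysis of the target

Emmaosunin (12) is 5-hydroxy-3,6,7,8-tetramethoxy-2-(3-methoxyphenyl)chromen-4-one, a flavone in which the pyranone ring C is fused to a benzene ring A and carries the 3-methoxyphenyl ring B at C2 and a methoxy group at C3. The molecule is planar and has no stereocentre, so the task is entirely one of substitution pattern. Ring A is hexasubstituted: C5 carries the hydroxyl, C6, C7 and C8 carry methoxy groups, C8a carries the ring oxygen O1 and C4a the C4 carbonyl. Three points are sensitive: the 5-hydroxyl, which must end up free while its neighbours are methyl ethers; the methyl ethers next to a carbonyl, which Lewis acids cleave; and the electron-rich polyphenols that precede ring A, which oxidise in air under base. The difficulty is to place five oxygen atoms of three kinds around one benzene ring without a long series of aromatic substitutions and without a final selective demethylation. The plan rests on this: the oxygens at C5, C7 and C8a are mutually meta, as in phloroglucinol, the carbons between them (C6 and C8) carry methoxy groups, and C4a carries the acyl carbon C4, whose neighbour C3 is again methoxylated. Read along C3–C4–C4a–C8a–C8–C7–C6–C5, this is an eight-carbon chain in which carbonyl carbons alternate with carbons that bear a methoxy group or, at C4a, only hydrogen, which is the pattern of a folded polyketide. Ring A is also symmetric about the C4a–C7 axis until ring C is closed, so the two oxygens ortho to the acyl group need not be told apart.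

## Retrosynthetic reasoning

**O1–C2 of ring C.** The target 12 is opened at O1–C2 to the 1,3-diketone 11. In 11 the two phenolic hydroxyls flanking the acyl group are equivalent, so the forward cyclodehydration cannot give a regioisomer. The hydroxyl that is not used becomes the chelated 5-OH with no protection or deprotection. The forward step has to add a phenol oxygen to the aroyl carbonyl and dehydrate under acid.

**C2–C3 of the flavone, by acyl transfer.** Diketone 11 is cut between the methoxy-bearing carbon and the aroyl carbonyl. The aroyl group is first placed on one ortho oxygen, giving ester 10, and then moved to carbon; 10 comes from dihydroxy ketone 8 and acid chloride 9. Cutting here and not at C3–C4 keeps the methoxyacetyl group on ring A, where it has been since the ring was made. The forward reaction must form the enolate of an α-methoxy ketone next to a free phenol and transfer the acyl group through a six-membered transition state.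

**O–CH3 at C7.** Ketone 8 is simplified to the triol 7 by removing the methyl group from the oxygen para to the ketone. This is the only ring-A methyl group that the chain does not supply. Forward, one of three phenols must be methylated. The wanted one is the most acidic and the only one that is not next to the acyl group.

**C4a–C5, the strategic cut.** Ring A of 7 is opened between the acyl-bearing carbon and one of its oxygenated neighbours in the retro-Claisen sense. The ring carbon becomes an ester carbon and the acyl-bearing carbon becomes the central CH2 of a 1,3-diketone. The result is the linear triketo ester 6. Its C2 and C4 are the methoxy-bearing carbons of ring A, and its terminal methoxymethyl carbon C8 is the future C3 of the flavone. This bond is chosen over any bond made by aromatic substitution because its formation delivers all five ring-A oxygens, the C4 carbonyl and the C3 methoxy group at once. The forward reaction must make the doubly activated C6 attack the ester and must avoid aldol closure and chain cleavage.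

**C6–C7 of the chain.** Triketo ester 6 is cut between its terminal methoxyacetyl group and the rest, giving diketo ester 4 and the methoxyacetyl donor 5. The bond lies at the chain end, where the carbanion of a polyanion is the last formed and the most reactive. Forward, triply deprotonated 4 must be acylated once without proton exchange. An N-methoxy-N-methyl amide is used because its adduct does not collapse before the quench.

**C4–C5 of the chain.** In the same way 4 is cut into keto ester 2 and the acetyl donor 3. The nucleophile is the γ-carbon of the dianion of 2, its only second site of deprotonation, so regiochemistry is not in question.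

**C2–C3 of the chain.** Keto ester 2 is the Claisen self-condensation product of ester 1. The whole chain thus comes from 1 (twice), 3 and 5, all simple acyl building blocks.

## Alternatives that were turned down

**Alternative 1:** Ring C is taken apart at O1–C8a, C4–C4a and O1–C2, leaving a symmetrical tetramethoxy aryne and an arylpropiolic acid. In the forward direction a fluoride source such as CsF would release the aryne from the silyl triflate A2. The carboxylate of the propiolic acid A3 adds to it, and the aryl anion attacks its own ester carbonyl so that the acyl group moves from oxygen to carbon. The freed phenoxide then closes onto the ynone by 6-endo-dig conjugate addition to give the flavone A1.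
- For: three bonds form in one flask, two stable aromatic partners are joined convergently, and the two ends of the aryne are identical, so no regiochemical question arises. On convergence and on robustness of intermediates this alternative is stronger than the chosen plan, which passes through labile open-chain polyketones.
- Against: A1 has neither the C3 oxygen nor the free 5-hydroxyl. C3 would have to be hydroxylated and methylated on an electron-rich flavone, and the 5-methoxy group then cleaved selectively, which is three operations after the key step. A2 is a hexasubstituted benzene that needs its own multistep preparation. Each aryne carbon is flanked by a methoxy group, which hinders the carboxylate addition.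
- In exchange, the chosen route obtains the complete oxygenation pattern, including the C3 methoxy group and the 5-OH, from the ring-forming step and is shorter overall.

**Alternative 2:** Ring A is cut at C8–C8a and C4a–C5, so that it is grown on a preformed pyranone from a squaric ester. Lithium–halogen exchange on bromopyranone A7 and addition to dimethyl squarate A6 would give the 4-hydroxycyclobutenone A5. On heating, four-electron ring opening gives a dienylketene. Its ketene carbon bonds to the unsubstituted carbon next to the pyranone oxygen by six-electron electrocyclisation, and tautomerisation gives the hydroquinone A4. Methylation of the 8-hydroxyl would finish the synthesis.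
- For: the squarate delivers C5 to C8 with both methoxy groups in place, and rings B and C are present from the start. The two hydroxyls of A4 differ sharply, since the 5-OH is chelated and the 8-OH is not. The last methylation is therefore more secure than the para-selective methylation of 7 in the chosen route, and on that point this alternative is the stronger.
- Against: a 4-pyranone metallated at C5 is prone to ring opening and to attack by the exchange reagent. The electrocyclisation has to engage a double bond of a cross-conjugated pyranone, not a simple arene or alkene. A4 is an air-sensitive hydroquinone that oxidises to the quinone. A7 is itself several steps from purchasable material, so the step count is comparable or longer.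
- In exchange, the chosen route starts from commodity esters and amides, needs no organolithium chemistry on a heterocycle, and owes its regiochemistry to symmetry.

**Alternative 3:** Ring C is cut at C4–C4a, leaving the aryl enol ether acid A9, which derives from the phenol A10. In P2O5/CH3SO3H the acid would be activated to an acylium equivalent. This attacks the one unsubstituted carbon of the tetramethoxyphenoxy ring and closes ring C by intramolecular Friedel–Crafts acylation to the pentamethoxyflavone A8.
- For: only one ring-A position is open, so regiochemistry is fixed. The 2-aryl and 3-methoxy groups are already present and all intermediates are stable aromatic compounds. As a single ring closure it is the most dependable of the four key steps.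
- Against: A8 is permethylated, so the synthesis must end with a selective 5-O-demethylation in the presence of five other methyl ethers, one of which (at C3) also sits next to the carbonyl. A10 is not a commodity. A9 is a tetrasubstituted enol ether whose geometry (acid cis to aryloxy) must be set and kept. In strong acid it can isomerise and then acylate the 3-methoxyphenyl ring, para to its methoxy group, to an indenone.
- The steps to A9, the closure and the demethylation together exceed the chosen route, which places the free 5-hydroxyl by construction and needs no deprotection.

Key step: step 4

Assumption: compounds 2, 4, 6 and 11 are drawn as keto forms; their methoxy-bearing sp3 carbons are labile, unspecified centres that all become sp2 carbons of 12, and amide 5 is taken to be purchasable.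

## Steps

Step 1
Reactants: 1 methyl methoxyacetate (two molecules)
Product: 2 methyl 2,4-dimethoxy-3-oxobutanoate
Conditions: NaH (0.55 equiv), THF, 0 → 60 °C; then cold aq. HCl
Reagents that add atoms: none
Why: Claisen self-condensation: the sodium enolate of 1 acylates a second molecule of 1, and deprotonation of the β-keto ester formed pulls the equilibrium to 2. Only one enolate and one electrophile are present, so no crossed products can arise.

Step 2
Reactants: 2 methyl 2,4-dimethoxy-3-oxobutanoate; 3 N-methoxy-N-methylacetamide
Product: 4 methyl 2,4-dimethoxy-3,5-dioxohexanoate
Conditions: LiN(i-Pr)2 (2.1 equiv), THF, −78 → −20 °C; 3, −78 → 0 °C; cold 1 M HCl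
Reagents that add atoms: none
Why: γ-Acylation of a β-keto ester dianion (Weinreb ketone synthesis): after C2, the only further acidic carbon is C4, and this more basic carbanion adds to the amide. The chelated tetrahedral adduct survives until the acid quench, which prevents both proton exchange with the more acidic product and double addition.

Step 3
Reactants: 4 methyl 2,4-dimethoxy-3,5-dioxohexanoate; 5 N,2-dimethoxy-N-methylacetamide
Product: 6 methyl 2,4,8-trimethoxy-3,5,7-trioxooctanoate
Conditions: LiN(i-Pr)2 (3.1 equiv), THF, −78 → 0 °C; 5, −78 → −20 °C; cold 1 M HCl
Reagents that add atoms: none
Why: Terminal acylation of the trianion of a 3,5-diketo ester (polyanion acylation, Weinreb ketone synthesis): C2 and C4 are ionised first, then the methyl carbon C6, and this last-formed carbanion is the one that attacks amide 5. The lithium chelate of the adduct protects the new ketone until the cold quench; 6 is taken on crude because it lactonises and dehydrates easily.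

Step 4
Reactants: 6 methyl 2,4,8-trimethoxy-3,5,7-trioxooctanoate
Product: 7 2-methoxy-1-(2,4,6-trihydroxy-3,5-dimethoxyphenyl)ethanone
Conditions: Mg(OMe)2 (4 equiv), MeOH, 25 → 60 °C, Ar; then cold 1 M HCl
Reagents that add atoms: none
Why: Mg(OMe)2 turns the chain into magnesium enolates of its 1,3-dicarbonyl units, and the doubly activated C6, held as the C5/C7 diketonate, adds to the ester carbonyl C1, which is made more electrophilic by its α-methoxy group and by magnesium bridging the C1 and C3 oxygens. Collapse of the tetrahedral adduct expels methoxide and gives the non-aromatic triketone tautomer of 7, which enolises at once to the benzene ring, so the closure is irreversible and forms the bond that becomes C4a–C5 of the flavone. The closest known reaction type is the alkoxide- or magnesium-mediated Claisen (Dieckmann-type) cyclisation of 3,5,7-triketo esters to acylphloroglucinols. Ring A closes in the 6-exo-trig mode, the attacked ester C=O lying outside the six-membered ring that forms. No stereocentre is created, and the two labile centres C2 and C4 of 6 become sp2 ring carbons. The selectivity needed is carbon acylation at C1 in preference to the two aldol closures: attack of C2 on the C7 ketone would give a quaternary C(OMe)(CO2Me) carbon that cannot dehydrate to an arene and therefore reverts, and attack of C8 on the C3 ketone requires enolisation of a singly activated methoxymethyl group, which a base as weak as Mg(OMe)2 in methanol does not bring about. Lactonisation through the C5 enol oxygen is undone by methoxide, so the equilibrating mixture should drain into the aromatic product.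

Step 5
Reactants: 7 2-methoxy-1-(2,4,6-trihydroxy-3,5-dimethoxyphenyl)ethanone
Product: 8 1-(2,6-dihydroxy-3,4,5-trimethoxyphenyl)-2-methoxyethanone
Conditions: Me2SO4 (1.0 equiv), K2CO3 (1.0 equiv), acetone, 0 → 25 °C, Ar
Reagents that add atoms: dimethyl sulfate, COS(=O)(=O)OC
Why: Site-selective Williamson O-methylation: the 4-hydroxyl, para to the acyl group and not chelated to it, is the most acidic, so one equivalent of base ionises it alone and one equivalent of electrophile methylates there. The two ortho hydroxyls are hydrogen-bonded and shielded by the acyl group.

Step 6
Reactants: 8 1-(2,6-dihydroxy-3,4,5-trimethoxyphenyl)-2-methoxyethanone; 9 3-methoxybenzoyl chloride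
Product: 10 3-hydroxy-4,5,6-trimethoxy-2-(methoxyacetyl)phenyl 3-methoxybenzoate
Conditions: 9 (1.05 equiv), Et3N (1.2 equiv), DMAP (cat.), CH2Cl2, 0 °C
Reagents that add atoms: none
Why: O-Acylation of a phenol by an acid chloride under nucleophilic catalysis (esterification). The two hydroxyls of 8 are equivalent, and the one left in 10 is chelated to the ketone and hindered, so one equivalent of 9 should stop at the monoester.

Step 7
Reactants: 10 3-hydroxy-4,5,6-trimethoxy-2-(methoxyacetyl)phenyl 3-methoxybenzoate
Product: 12 emmaosunin (5-hydroxy-3,6,7,8-tetramethoxy-2-(3-methoxyphenyl)chromen-4-one), via β-diketone 11 (not isolated)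
Conditions: LiN(SiMe3)2 (3.5 equiv), THF, −78 → 0 °C; aq. HCl, solvent exchange; then AcOH, H2SO4 (cat.), 95 °C
Reagents that add atoms: none
Why: Baker–Venkataraman rearrangement followed by acid cyclodehydration: the lithium enolate of the methoxyacetyl group attacks the neighbouring aryl ester through a six-membered transition state and the aroyl group moves from oxygen to carbon, giving 11. In hot AcOH/H2SO4 a phenolic hydroxyl adds to the aroyl carbonyl and water is lost to form ring C; the two ortho hydroxyls of 11 are equivalent, so either closure gives 12 with the other hydroxyl as the chelated 5-OH.

## Compound list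

1 | methyl methoxyacetate | COCC(=O)OC | starting material
2 | methyl 2,4-dimethoxy-3-oxobutanoate (racemic, enolisable) | COCC(=O)C(OC)C(=O)OC | intermediate
3 | N-methoxy-N-methylacetamide | CC(=O)N(C)OC | starting material
4 | methyl 2,4-dimethoxy-3,5-dioxohexanoate (labile epimers and enol forms) | CC(=O)C(OC)C(=O)C(OC)C(=O)OC | intermediate
5 | N,2-dimethoxy-N-methylacetamide | COCC(=O)N(C)OC | starting material
6 | methyl 2,4,8-trimethoxy-3,5,7-trioxooctanoate (labile epimers and enol forms) | COCC(=O)CC(=O)C(OC)C(=O)C(OC)C(=O)OC | intermediate
7 | 2-methoxy-1-(2,4,6-trihydroxy-3,5-dimethoxyphenyl)ethanone | COCC(=O)c1c(O)c(OC)c(O)c(OC)c1O | intermediate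
8 | 1-(2,6-dihydroxy-3,4,5-trimethoxyphenyl)-2-methoxyethanone | COCC(=O)c1c(O)c(OC)c(OC)c(OC)c1O | intermediate
9 | 3-methoxybenzoyl chloride | COc1cccc(C(=O)Cl)c1 | starting material
10 | 3-hydroxy-4,5,6-trimethoxy-2-(methoxyacetyl)phenyl 3-methoxybenzoate | COCC(=O)c1c(O)c(OC)c(OC)c(OC)c1OC(=O)c1cccc(OC)c1 | intermediate
11 | 1-(2,6-dihydroxy-3,4,5-trimethoxyphenyl)-2-methoxy-3-(3-methoxyphenyl)propane-1,3-dione (racemic, enolisable; not isolated) | COc1cccc(C(=O)C(OC)C(=O)c2c(O)c(OC)c(OC)c(OC)c2O)c1 | intermediate
12 | emmaosunin, 5-hydroxy-3,6,7,8-tetramethoxy-2-(3-methoxyphenyl)chromen-4-one | COc1cccc(-c2oc3c(OC)c(OC)c(OC)c(O)c3c(=O)c2OC)c1 | target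

## Step count and least certain steps

Total step count: 7. Longest linear sequence: 7 steps (1 → 2 → 4 → 6 → 7 → 8 → 10 → 12).

**Step 4 (key step).** The most likely failure is cleavage of the chain by retro-Claisen attack of methoxide on the ketones that flank the methoxy-bearing carbons, together with diversion into oxygen cyclisation (lactone, then pyranone by dehydration). Both CH(OMe) positions make their neighbouring ketones more electrophilic, and the acylating ester is deactivated whenever C2 is enolised. The fallback gives up the chain folding and builds 8 on a preformed benzene ring. It sets out from amide 5. Purchased pentamethoxybenzene F1 is lithiated at its only ring hydrogen, which lies between two methoxy groups (n-BuLi, TMEDA, THF, 0 °C, directed ortho-lithiation). The aryllithium is acylated by 5 to give 2-methoxy-1-(2,3,4,5,6-pentamethoxyphenyl)ethanone F2. Excess BCl3 (CH2Cl2, −78 → 25 °C) should then cleave the two methyl ethers ortho to the ketone, the only ones that can reach boron held on the carbonyl oxygen. The route is rejoined at 8, and steps 4 and 5 are bypassed.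

**Step 3.** The most likely failure is incomplete formation of the triply charged enolate, or its quenching by proton transfer from amide 5, followed by loss of 6 through lactonisation during work-up. Three neighbouring negative charges on a chain with two donor methoxy groups make the last deprotonation slow. The fallback replaces the polyanion by its neutral silyl equivalent. From 4, Me3SiCl/Et3N followed by LiN(i-Pr)2/Me3SiCl should give the tris(silyl enol ether) 1,2,4-trimethoxy-1,3,5-tris(trimethylsilyloxy)hexa-1,3,5-triene F3. Its terminal CH2 carbon is acylated by methoxyacetyl chloride F4 (CH2Cl2, −78 °C, Mukaiyama-type acylation of a silyl polyenol ether). Aqueous work-up removes the remaining silyl groups and the route comes back at 6.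

**Step 5.** The most likely failure is methylation spreading to an ortho hydroxyl, because the 4-hydroxyl of 7, though the most acidic, sits between two methoxy groups. The fallback postpones the methylation until the 5-hydroxyl is protected by chelation in the flavone. From 7, the polyanion formed with LiN(SiMe3)2 (5 equiv, THF, −78 °C) is acylated on carbon by 9 to give 1-(2,4,6-trihydroxy-3,5-dimethoxyphenyl)-2-methoxy-3-(3-methoxyphenyl)propane-1,3-dione F5. AcOH/H2SO4 at 95 °C closes ring C to 5,7-dihydroxy-3,6,8-trimethoxy-2-(3-methoxyphenyl)chromen-4-one F6. In F6 only the 7-hydroxyl is free of chelation, so Me2SO4/K2CO3 in acetone should methylate it alone. The route arrives directly at 12, and steps 5 to 7 are bypassed.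

**Step 7.** The most likely failure is cleavage of the aryl ester of 10 by the amide base, or intermolecular acyl transfer in place of the intramolecular shift. The enolate of the methoxyacetyl group is hindered, and the neighbouring phenoxide lowers the acidity of the ketone. The fallback forms the carbon–carbon bond directly. From 8, LiN(SiMe3)2 (4 equiv, THF, −78 °C) gives the bis-phenoxide enolate, which 9 acylates on carbon. This gives 11 without passing through 10, and 11 is cyclised with AcOH/H2SO4 as in step 7. No new compound is involved.

## Further compounds

F1 | step 4 | pentamethoxybenzene (purchased) | COc1cc(OC)c(OC)c(OC)c1OC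
F2 | step 4 | 2-methoxy-1-(2,3,4,5,6-pentamethoxyphenyl)ethanone | COCC(=O)c1c(OC)c(OC)c(OC)c(OC)c1OC
F3 | step 3 | 1,2,4-trimethoxy-1,3,5-tris(trimethylsilyloxy)hexa-1,3,5-triene (mixture of double-bond isomers) | C=C(O[Si](C)(C)C)C(OC)=C(O[Si](C)(C)C)C(OC)=C(OC)O[Si](C)(C)C
F4 | step 3 | methoxyacetyl chloride (purchased) | COCC(=O)Cl
F5 | step 5 | 1-(2,4,6-trihydroxy-3,5-dimethoxyphenyl)-2-methoxy-3-(3-methoxyphenyl)propane-1,3-dione (racemic, enolisable) | COc1cccc(C(=O)C(OC)C(=O)c2c(O)c(OC)c(O)c(OC)c2O)c1
F6 | step 5 | 5,7-dihydroxy-3,6,8-trimethoxy-2-(3-methoxyphenyl)chromen-4-one | COc1cccc(-c2oc3c(OC)c(O)c(OC)c(O)c3c(=O)c2OC)c1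
F0 | step 7 | none | none
A1 | alternative 1 | 5,6,7,8-tetramethoxy-2-(3-methoxyphenyl)chromen-4-one | COc1cccc(-c2cc(=O)c3c(OC)c(OC)c(OC)c(OC)c3o2)c1
A2 | alternative 1 | 2,3,4,5-tetramethoxy-6-(trimethylsilyl)phenyl trifluoromethanesulfonate | COc1c(OC)c(OC)c(OS(=O)(=O)C(F)(F)F)c([Si](C)(C)C)c1OC
A3 | alternative 1 | 3-(3-methoxyphenyl)prop-2-ynoic acid | COc1cccc(C#CC(=O)O)c1
A4 | alternative 2 | 5,8-dihydroxy-3,6,7-trimethoxy-2-(3-methoxyphenyl)chromen-4-one | COc1cccc(-c2oc3c(O)c(OC)c(OC)c(O)c3c(=O)c2OC)c1
A5 | alternative 2 | 4-hydroxy-2,3-dimethoxy-4-[5-methoxy-6-(3-methoxyphenyl)-4-oxo-4H-pyran-3-yl]cyclobut-2-en-1-one (racemic) | COC1=C(OC)C(O)(c2coc(-c3cccc(OC)c3)c(OC)c2=O)C1=O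
A6 | alternative 2 | 3,4-dimethoxycyclobut-3-ene-1,2-dione (dimethyl squarate) | COC1=C(OC)C(=O)C1=O
A7 | alternative 2 | 5-bromo-3-methoxy-2-(3-methoxyphenyl)pyran-4-one | COc1cccc(-c2occ(Br)c(=O)c2OC)c1
A8 | alternative 3 | 3,5,6,7,8-pentamethoxy-2-(3-methoxyphenyl)chromen-4-one | COc1cccc(-c2oc3c(OC)c(OC)c(OC)c(OC)c3c(=O)c2OC)c1
A9 | alternative 3 | (E)-2-methoxy-3-(3-methoxyphenyl)-3-(2,3,4,5-tetramethoxyphenoxy)prop-2-enoic acid | COc1cccc(/C(Oc2cc(OC)c(OC)c(OC)c2OC)=C(\OC)C(=O)O)c1
A10 | alternative 3 | 2,3,4,5-tetramethoxyphenol | COc1cc(O)c(OC)c(OC)c1OC
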